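**Plan**

- Retrosynthesis: the n-propyl end of the butanoyl group is traced back to a cyclopropane (C–C hydrogenolysis). Ring 1, the butanoyl-bearing ring (C1 = ring C=O between acyl carbon C2 and bridge carbon C6; C4 = CMe2), is then cut at C1–C2 and C4–C5.
- Enabling feature: in ring 1, C5–C6–C1 is a 2-substituted malonyl unit and C2 and C4 are the two α-carbons of the C3 ketone. Ring 1 is therefore a 1,3-diacyl electrophile joined to the two carbanion sites of a β-diketone dianion; ring 2 and the CH2 bridge ride on the malonyl carbon C6.
- Forward: ring 2 arises first by geminal C-methylation of flopropione. The bridge carbon and the malonyl unit are then annulated onto it as a temporary enol-lactone ring (ethoxymethylenemalonate, then hydrogenation), which activates one malonyl carbonyl.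
- Ring 1 is formed last, in one [3+3] operation, from this lactone and the dianion of 1-cyclopropyl-4-methylpentane-1,3-dione. The lactone ring opens in the same step. The cyclopropane is a non-enolizable latent n-propyl group that fixes the dianion regiochemistry, and it is opened by hydrogenolysis at the end.
- Stereochemistry: the target has no stereocentre; the only one on the route (C3 of the lactone, racemic) is destroyed in the key step.

Key step: step 5

Assumption: in step 2 the pyranone is taken to close onto the enol oxygen next to the gem-dimethyl carbon of ring 2; closure onto the other flanking oxygen would give an isomeric lactone that converges on the same open-chain intermediate in step 5.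

**Step 1**
Reactants: 1 1-(2,4,6-trihydroxyphenyl)propan-1-one (flopropione)
Product: 2 3,5-dihydroxy-4,4-dimethyl-2-propanoylcyclohexa-2,5-dien-1-one (propionylfilicinic acid)
Conditions: NaOMe (3 equiv), MeI (2.2 equiv), MeOH, 0 °C to rt; then aq. HCl
Reagents that add atoms: iodomethane, CI
Why: Double C-methylation at one free ring carbon of the acylphloroglucinol anion (dearomatizing geminal C-alkylation) is the standard entry to acylfilicinic acids, and limiting MeI to about two equivalents should leave the second ring CH free.

**Step 2**
Reactants: 2 3,5-dihydroxy-4,4-dimethyl-2-propanoylcyclohexa-2,5-dien-1-one; 3 diethyl 2-(ethoxymethylidene)propanedioate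
Product: 4 ethyl 7-hydroxy-8,8-dimethyl-2,5-dioxo-6-propanoyl-5,8-dihydro-2H-chromene-3-carboxylate
Conditions: NaOEt (2.2 equiv), EtOH, reflux; then 2 M HCl, 0 °C
Reagents that add atoms: none
Why: The last free ring carbon of 2 should displace ethoxide from the ethoxymethylene malonate (addition–elimination, Knoevenagel-type) and the adjacent enol oxygen should then lactonize onto the cis ester on acidification, the known 2-pyranone annulation of cyclic 1,3-diones.

**Step 3**
Reactants: 4 ethyl 7-hydroxy-8,8-dimethyl-2,5-dioxo-6-propanoyl-5,8-dihydro-2H-chromene-3-carboxylate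
Product: 5 ethyl 7-hydroxy-8,8-dimethyl-2,5-dioxo-6-propanoyl-3,4,5,8-tetrahydro-2H-chromene-3-carboxylate (racemic at C3)
Conditions: H2 (1 atm), Pd/C, EtOAc, rt
Reagents that add atoms: none
Why: Catalytic hydrogenation should saturate only the electron-poor C3=C4 bond of the 2-pyranone (an alkylidene malonate), because the tetrasubstituted push–pull enol double bonds and the chelated triketone of ring 2 are inert to H2/Pd; the new C3 centre is racemic and is erased in step 5.

**Step 4**
Reactants: 6 1-cyclopropylethan-1-one; 7 methyl 2-methylpropanoate
Product: 8 1-cyclopropyl-4-methylpentane-1,3-dione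
Conditions: NaH (2.2 equiv), THF, reflux; then aq. HCl
Reagents that add atoms: none
Why: Crossed Claisen condensation in which the ketone enolizes only at its methyl group (the cyclopropyl methine does not enolize) and irreversible formation of the β-diketonate drives the acylation by the ester.

**Step 5**
Reactants: 5 ethyl 7-hydroxy-8,8-dimethyl-2,5-dioxo-6-propanoyl-3,4,5,8-tetrahydro-2H-chromene-3-carboxylate; 8 1-cyclopropyl-4-methylpentane-1,3-dione
Product: 12 2-(cyclopropanecarbonyl)-6-[(2,4-dihydroxy-3,3-dimethyl-6-oxo-5-propanoylcyclohexa-1,4-dien-1-yl)methyl]-3,5-dihydroxy-4,4-dimethylcyclohexa-2,5-dien-1-one, via sodium lithium dienediolate 9 (not isolated), via ketene ester 10 (not isolated), via open-chain triketo ester 11 (not isolated)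
Conditions: 8 (3.3 equiv), NaH (3.3 equiv), THF, 0 °C; n-BuLi (3.3 equiv), 0 °C; then 5 in THF, −78 °C to rt, then 50 °C; 1 M HCl, 0 °C
Reagents that add atoms: none
Why: Proposed new method: two equivalents of dianion 9 should deprotonate the ring-2 enol and the malonate-type C3–H of lactone 5, whose enol-ester C–O bond then breaks by E1cB elimination (the temporary lactone ring opens with the ring-2 enolate as leaving group) to give ketene 10, the only electrophile in a medium where every other carbonyl is masked as an enolate. The tertiary carbanion terminus of a third equivalent of 9 should add to the sp carbon of 10 and forge the quaternary C4–C5 bond of open-chain triketo ester 11, and on warming the central carbon of its 1,3-diketonate should attack the ethyl ester and expel ethoxide (Claisen condensation of Dieckmann type), which closes ring 1 through the C1–C2 bond as a 6-(enolendo)-exo-trig process and is pulled forward by deprotonation of the acyl-trione. The closest known reaction types are the γ-C-acylation of β-dicarbonyl dianions at an isopropyl methine, the ketene (E1cB) pathway of activated malonate esters and the biomimetic Claisen cyclization of 3,5,7-triketo esters to acylphloroglucinols; their union as a [3+3] annulation of a diketone dianion with a malonate enol lactone is new. No stereocentre is formed and the racemic centre of 5 becomes sp2. The step needs the second deprotonation of 8 to occur at the isopropyl methine, which the cyclopropane secures because its own α-C–H cannot be enolized without building an exocyclic double bond on the three-membered ring and no other C–H acid is present. C- over O-acylation is expected from a localized tertiary carbanion meeting a small linear ketene, and Claisen rather than aldol closure from the fact that all ketones of 11 are deactivated as enolates while the doubly enolized product is the thermodynamic sink.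

**Step 6**
Reactants: 12 2-(cyclopropanecarbonyl)-6-[(2,4-dihydroxy-3,3-dimethyl-6-oxo-5-propanoylcyclohexa-1,4-dien-1-yl)methyl]-3,5-dihydroxy-4,4-dimethylcyclohexa-2,5-dien-1-one
Product: 13 2-butanoyl-6-[(2,4-dihydroxy-3,3-dimethyl-6-oxo-5-propanoylcyclohexa-1,4-dien-1-yl)methyl]-3,5-dihydroxy-4,4-dimethylcyclohexa-2,5-dien-1-one (target, CNP0260944.0)
Conditions: H2 (5 bar), Pd/C, EtOAc–AcOH, 50 °C
Reagents that add atoms: none
Why: Hydrogenolysis of a cyclopropyl ketone cleaves the ring C–C bond that adjoins the carbonyl and overlaps with its π system, which should unveil the unbranched propyl chain of the butanoyl group while the enolized trione rings and the methylene bridge stay untouched.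

**Compound list**

1 | 1-(2,4,6-trihydroxyphenyl)propan-1-one (flopropione) | CCC(=O)c1c(O)cc(O)cc1O | starting material
2 | 3,5-dihydroxy-4,4-dimethyl-2-propanoylcyclohexa-2,5-dien-1-one (propionylfilicinic acid) | CCC(=O)C1=C(O)C(C)(C)C(O)=CC1=O | intermediate
3 | diethyl 2-(ethoxymethylidene)propanedioate | CCOC=C(C(=O)OCC)C(=O)OCC | starting material
4 | ethyl 7-hydroxy-8,8-dimethyl-2,5-dioxo-6-propanoyl-5,8-dihydro-2H-chromene-3-carboxylate | CCOC(=O)C1=CC2=C(OC1=O)C(C)(C)C(O)=C(C(=O)CC)C2=O | intermediate
5 | ethyl 7-hydroxy-8,8-dimethyl-2,5-dioxo-6-propanoyl-3,4,5,8-tetrahydro-2H-chromene-3-carboxylate (racemic at C3) | CCOC(=O)C1CC2=C(OC1=O)C(C)(C)C(O)=C(C(=O)CC)C2=O | intermediate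
6 | 1-cyclopropylethan-1-one | CC(=O)C1CC1 | starting material
7 | methyl 2-methylpropanoate | COC(=O)C(C)C | starting material
8 | 1-cyclopropyl-4-methylpentane-1,3-dione | CC(C)C(=O)CC(=O)C1CC1 | intermediate
9 | sodium lithium 1-cyclopropyl-4-methylpenta-1,3-diene-1,3-bis(olate) (dianion of 8, not isolated) | [Na+].[Li+].CC(C)=C([O-])C=C([O-])C1CC1 | intermediate
10 | ethyl 2-[(2,4-dihydroxy-3,3-dimethyl-6-oxo-5-propanoylcyclohexa-1,4-dien-1-yl)methyl]-3-oxoprop-2-enoate (ketene, drawn neutral, present as its dianion, not isolated) | CCOC(=O)C(=C=O)CC1=C(O)C(C)(C)C(O)=C(C(=O)CC)C1=O | intermediate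
11 | ethyl 7-cyclopropyl-2-[(2,4-dihydroxy-3,3-dimethyl-6-oxo-5-propanoylcyclohexa-1,4-dien-1-yl)methyl]-4,4-dimethyl-3,5,7-trioxoheptanoate (drawn neutral, present as its polyanion, not isolated) | CCOC(=O)C(CC1=C(O)C(C)(C)C(O)=C(C(=O)CC)C1=O)C(=O)C(C)(C)C(=O)CC(=O)C1CC1 | intermediate
12 | 2-(cyclopropanecarbonyl)-6-[(2,4-dihydroxy-3,3-dimethyl-6-oxo-5-propanoylcyclohexa-1,4-dien-1-yl)methyl]-3,5-dihydroxy-4,4-dimethylcyclohexa-2,5-dien-1-one | O=C(C1CC1)C1=C(O)C(C)(C)C(O)=C(CC2=C(O)C(C)(C)C(O)=C(C(=O)CC)C2=O)C1=O | intermediate
13 | 2-butanoyl-6-[(2,4-dihydroxy-3,3-dimethyl-6-oxo-5-propanoylcyclohexa-1,4-dien-1-yl)methyl]-3,5-dihydroxy-4,4-dimethylcyclohexa-2,5-dien-1-one | CCCC(=O)C1=C(O)C(C)(C)C(O)=C(CC2=C(O)C(C)(C)C(O)=C(C(=O)CC)C2=O)C1=O | target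

**Step count**

Total steps: 6. Longest linear sequence: 5 (steps 1, 2, 3, 5, 6); step 4 is a one-step side branch.

**Steps most likely to fail**

1. Step 5 (proposed new method).
   - What may go wrong: the E1cB opening of the lactone enolate may be too slow at temperatures that dianion 9 tolerates, so that the carbanion is lost by proton transfer from the solvent. O-acylation or incomplete Claisen closure of the polyanion may leave open-chain material. Prolonged heating in base may let the two halves exchange across the methylene bridge.
   - Fallback (known chemistry only), setting out from 2 and rejoining the route at 13: a Mannich reaction of 2 with aqueous formaldehyde and piperidine (EtOH, rt) should give 3,5-dihydroxy-4,4-dimethyl-6-(piperidin-1-ylmethyl)-2-propanoylcyclohexa-2,5-dien-1-one F1. In parallel, commercial 1-(2,4,6-trihydroxyphenyl)butan-1-one would be gem-dimethylated under the conditions of step 1 (NaOMe, MeI, MeOH) to 2-butanoyl-3,5-dihydroxy-4,4-dimethylcyclohexa-2,5-dien-1-one F2. Heating F1 with F2 (EtOH, 80 °C) should expel piperidine, generate the ring-2 methide and add F2 through its free ring carbon, which would give 13 directly; steps 2 to 6 are then not needed.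

2. Step 6.
   - What may go wrong: hydrogenolysis of a cyclopropane conjugated to an enolized, chelated acyl group may be sluggish, and forcing conditions may start to reduce ring carbonyls.
   - Fallback, setting out from 12 and rejoining at 13: ring-opening of the cyclopropyl ketone with iodotrimethylsilane made in the flask (NaI, Me3SiCl, MeCN, 0 °C to rt, aqueous work-up) should give 6-[(2,4-dihydroxy-3,3-dimethyl-6-oxo-5-propanoylcyclohexa-1,4-dien-1-yl)methyl]-3,5-dihydroxy-2-(4-iodobutanoyl)-4,4-dimethylcyclohexa-2,5-dien-1-one F3. Radical deiodination (Bu3SnH, AIBN, toluene, 80 °C) should then give 13.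

3. Step 2.
   - What may go wrong: the last ring carbon of the acyl-trione may be a poor C-nucleophile, with competing O-attack on the ethoxymethylene malonate, or the lactone may close incompletely.
   - Fallback, setting out from 2 and rejoining at 5 (compound 4 and step 3 are bypassed): Michael addition of 2 to diethyl 2-methylidenepropanedioate (cat. Et3N, CH2Cl2, 0 °C) should give diethyl 2-[(2,4-dihydroxy-3,3-dimethyl-6-oxo-5-propanoylcyclohexa-1,4-dien-1-yl)methyl]propanedioate F4. Acid-catalysed lactonization (cat. TsOH, toluene, reflux, ethanol distilled off) should then close the enol lactone 5 at the correct oxidation level.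

**Further compounds**

F1 | step 5 | 3,5-dihydroxy-4,4-dimethyl-6-(piperidin-1-ylmethyl)-2-propanoylcyclohexa-2,5-dien-1-one | CCC(=O)C1=C(O)C(C)(C)C(O)=C(CN2CCCCC2)C1=O
F2 | step 5 | 2-butanoyl-3,5-dihydroxy-4,4-dimethylcyclohexa-2,5-dien-1-one | CCCC(=O)C1=C(O)C(C)(C)C(O)=CC1=O
F3 | step 6 | 6-[(2,4-dihydroxy-3,3-dimethyl-6-oxo-5-propanoylcyclohexa-1,4-dien-1-yl)methyl]-3,5-dihydroxy-2-(4-iodobutanoyl)-4,4-dimethylcyclohexa-2,5-dien-1-one | ICCCC(=O)C1=C(O)C(C)(C)C(O)=C(CC2=C(O)C(C)(C)C(O)=C(C(=O)CC)C2=O)C1=O
F4 | step 2 | diethyl 2-[(2,4-dihydroxy-3,3-dimethyl-6-oxo-5-propanoylcyclohexa-1,4-dien-1-yl)methyl]propanedioate | CCOC(=O)C(CC1=C(O)C(C)(C)C(O)=C(C(=O)CC)C1=O)C(=O)OCC
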